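The route rests on cutting the C1–C2 bond of the tetralone. The feature used is the 1,3-relation in the cyclohexanone ring between the C1 ketone, attached to C8a beside the C8 oxygen of the benzene ring, and the C3 carbinol. C1 becomes an aryl aldehyde; C2 and C3 become the terminal and the oxygen-bearing carbon of a 2-benzyloxyallyl group on C4a. One rhodium-catalysed hydroacylation adds the formyl C–H bond across this alkene, closing the six-membered ring and setting C3 as (S), the only stereocentre. The precursor is an achiral pentasubstituted benzaldehyde carrying the O-benzyl pyrone, phenyl and benzyloxy groups; one hydrogenolysis then frees all three hydroxyls.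

Key step: step 13

Remark: which antipode of the bisphosphine gives (S) on a 2-alkoxyallyl group cannot be read from the alkyl and aryl cases; the enantiomer of DTBM-SEGPHOS is chosen by a pilot run on 20.

Step 1
Reactants: 1 4-bromo-2-chloro-6-fluorobenzaldehyde; 2 benzyl alcohol
Product: 4 2-(benzyloxy)-4-bromo-6-chlorobenzaldehyde, via sodium benzyl oxide 3 (not isolated)
Conditions: NaH, THF, 0 °C; then 1, −20 → 0 °C
Reagents that add atoms: benzyl alcohol, OCc1ccccc1
Why: Nucleophilic aromatic substitution (addition–elimination): the fluoride ortho to the formyl group is displaced by the alkoxide far faster than chloride or bromide, so only the C–F position should react at this temperature.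

Step 2
Reactants: 4 2-(benzyloxy)-4-bromo-6-chlorobenzaldehyde; 5 phenylboronic acid
Product: 6 2-(benzyloxy)-6-chloro-4-phenylbenzaldehyde
Conditions: Pd(PPh3)4 (3 mol%), Na2CO3, toluene/EtOH/H2O, 80 °C
Reagents that add atoms: phenylboronic acid, OB(O)c1ccccc1
Why: Suzuki–Miyaura coupling: with triphenylphosphine-ligated zerovalent palladium the C–Br bond para to the formyl group should undergo oxidative addition well before the C–Cl bond, which is kept as the later handle at C4a.

Step 3
Reactants: 6 2-(benzyloxy)-6-chloro-4-phenylbenzaldehyde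
Product: 7 6-(benzyloxy)-2-chloro-3-iodo-4-phenylbenzaldehyde
Conditions: NIS, TFA, MeCN, rt
Reagents that add atoms: N-iodosuccinimide, O=C1CCC(=O)N1I
Why: Electrophilic aromatic iodination: the benzyloxy group is the only strong donor and directs para, to the position between chlorine and phenyl (the pattern of 3-haloanisoles), while the other free position, ortho to the ether, is shielded by the benzyl group; both positions are meta to the formyl group.

Step 4
Reactants: 8 tert-butyl acetate; 9 3-(trimethylsilyl)prop-2-ynal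
Product: 11 tert-butyl 3-hydroxy-5-(trimethylsilyl)pent-4-ynoate (racemic), via lithium enolate of tert-butyl acetate 10 (not isolated)
Conditions: LiN(iPr)2, THF, −78 °C; then 9; H2O
Reagents that add atoms: tert-butyl acetate, CC(=O)OC(C)(C)C; 3-(trimethylsilyl)prop-2-ynal, C[Si](C)(C)C#CC=O
Why: Aldol addition of an ester lithium enolate to a non-enolisable ynal (1,2-addition at low temperature); the carbinol centre forms as the racemate and is erased by the oxidation in step 7.

Step 5
Reactants: 11 tert-butyl 3-hydroxy-5-(trimethylsilyl)pent-4-ynoate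
Product: 12 tert-butyl 3-hydroxypent-4-ynoate (racemic)
Conditions: K2CO3 (cat.), MeOH, 0 °C
Reagents that add atoms: none
Why: Base-catalysed protodesilylation of the alkynylsilane by methanol, mild enough to leave the tert-butyl ester and the β-hydroxy ester untouched.

Step 6
Reactants: 7 6-(benzyloxy)-2-chloro-3-iodo-4-phenylbenzaldehyde; 12 tert-butyl 3-hydroxypent-4-ynoate
Product: 13 tert-butyl 5-[4-(benzyloxy)-2-chloro-3-formyl-6-phenylphenyl]-3-hydroxypent-4-ynoate (racemic carbinol)
Conditions: Pd(PPh3)2Cl2 (3 mol%), CuI (6 mol%), Et3N, THF, 40 °C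
Reagents that add atoms: tert-butyl 3-hydroxypent-4-ynoate, C#CC(O)CC(=O)OC(C)(C)C
Why: Sonogashira coupling: the electron-poor aryl iodide should add to zerovalent palladium under these mild conditions while the C–Cl bond stays intact, and the slim alkyne tolerates the two flanking substituents.

Step 7
Reactants: 13 tert-butyl 5-[4-(benzyloxy)-2-chloro-3-formyl-6-phenylphenyl]-3-hydroxypent-4-ynoate
Product: 14 tert-butyl 5-[4-(benzyloxy)-2-chloro-3-formyl-6-phenylphenyl]-3-oxopent-4-ynoate
Conditions: Dess–Martin periodinane, CH2Cl2, 0 °C → rt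
Reagents that add atoms: none
Why: Dess–Martin oxidation of the propargylic alcohol to the ynone under neutral conditions that spare the aryl aldehyde and the tert-butyl ester.

Step 8
Reactants: 14 tert-butyl 5-[4-(benzyloxy)-2-chloro-3-formyl-6-phenylphenyl]-3-oxopent-4-ynoate
Product: 15 6-(benzyloxy)-2-chloro-3-(4-hydroxy-2-oxo-2H-pyran-6-yl)-4-phenylbenzaldehyde
Conditions: (SPhos)AuNTf2 (5 mol%), MeNO2/AcOH, rt
Reagents that add atoms: none
Why: Gold-catalysed 6-endo-dig cyclisation of a tert-butyl 3-oxoalk-4-ynoate: the ester carbonyl oxygen attacks the gold-activated alkyne at the aryl-bearing carbon, isobutene is lost and protodeauration gives the 4-hydroxy-2-pyrone, the alkyne being meta to the formyl group and so out of reach of the aldehyde oxygen.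

Step 9
Reactants: 15 6-(benzyloxy)-2-chloro-3-(4-hydroxy-2-oxo-2H-pyran-6-yl)-4-phenylbenzaldehyde; 2 benzyl alcohol
Product: 16 6-(benzyloxy)-3-[4-(benzyloxy)-2-oxo-2H-pyran-6-yl]-2-chloro-4-phenylbenzaldehyde
Conditions: PPh3, DIAD, THF, 0 °C → rt
Reagents that add atoms: benzyl alcohol, OCc1ccccc1
Why: Mitsunobu alkylation: the acidic 4-hydroxy-2-pyrone is benzylated on the 4-oxygen, the usual site under these conditions, without a base that could touch the aldehyde.

Step 10
Reactants: 16 6-(benzyloxy)-3-[4-(benzyloxy)-2-oxo-2H-pyran-6-yl]-2-chloro-4-phenylbenzaldehyde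
Product: 17 6-(benzyloxy)-3-[4-(benzyloxy)-2-oxo-2H-pyran-6-yl]-4-phenyl-2-(4,4,5,5-tetramethyl-1,3,2-dioxaborolan-2-yl)benzaldehyde
Conditions: B2pin2, Pd2(dba)3 (2 mol%), XPhos (8 mol%), KOAc, 1,4-dioxane, 100 °C
Reagents that add atoms: bis(pinacolato)diboron, CC1(C)OB(OC1(C)C)B1OC(C)(C)C(C)(C)O1
Why: Miyaura borylation of an aryl chloride: zerovalent palladium carrying a bulky biarylphosphine should insert into the C–Cl bond, which is activated by the ortho formyl group although flanked on both sides, and acetate-assisted transmetalation with the diboron gives the pinacol boronate.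

Step 11
Reactants: 17 6-(benzyloxy)-3-[4-(benzyloxy)-2-oxo-2H-pyran-6-yl]-4-phenyl-2-(4,4,5,5-tetramethyl-1,3,2-dioxaborolan-2-yl)benzaldehyde; 18 2,3-dibromopropene
Product: 19 6-(benzyloxy)-3-[4-(benzyloxy)-2-oxo-2H-pyran-6-yl]-2-(2-bromoprop-2-en-1-yl)-4-phenylbenzaldehyde
Conditions: Pd(PPh3)4 (5 mol%), K2CO3, THF/H2O, 60 °C; 18 in excess
Reagents that add atoms: 2,3-dibromopropene, C=C(Br)CBr
Why: Suzuki–Miyaura allylation: zerovalent palladium ionises the allylic C–Br bond of 18 to a 2-bromoallyl palladium species that couples with the aryl boronate, while the vinylic C–Br bond, much slower with this catalyst, is kept and the excess of 18 suppresses a second coupling.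

Step 12
Reactants: 19 6-(benzyloxy)-3-[4-(benzyloxy)-2-oxo-2H-pyran-6-yl]-2-(2-bromoprop-2-en-1-yl)-4-phenylbenzaldehyde; 2 benzyl alcohol
Product: 20 6-(benzyloxy)-2-[2-(benzyloxy)prop-2-en-1-yl]-3-[4-(benzyloxy)-2-oxo-2H-pyran-6-yl]-4-phenylbenzaldehyde (achiral)
Conditions: CuI (10 mol%), 3,4,7,8-tetramethyl-1,10-phenanthroline (20 mol%), Cs2CO3, toluene, 80 °C; chromatography on Et3N-treated silica
Reagents that add atoms: benzyl alcohol, OCc1ccccc1
Why: Ullmann-type copper-catalysed C–O coupling of an alkenyl bromide with a primary alcohol: the copper alkoxide should replace the vinylic bromide without moving the double bond, the carbonate base being too weak to dehydrobrominate, and any exchange of benzyl oxide at the pyrone 4-position being degenerate.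

Step 13
Reactants: 20 6-(benzyloxy)-2-[2-(benzyloxy)prop-2-en-1-yl]-3-[4-(benzyloxy)-2-oxo-2H-pyran-6-yl]-4-phenylbenzaldehyde
Product: 21 (3S)-3,8-bis(benzyloxy)-5-[4-(benzyloxy)-2-oxo-2H-pyran-6-yl]-6-phenyl-3,4-dihydronaphthalen-1(2H)-one (tri-O-benzyl wailupemycin F)
Conditions: [Rh(cod)Cl]2 (2.5 mol%), DTBM-SEGPHOS (5.5 mol%, enantiomer selected for (S)-21), NaB[3,5-(CF3)2C6H3]4 (5 mol%), 1,4-dioxane, 60 °C
Reagents that add atoms: none
Why: Proposed new method: a cationic monovalent rhodium bisphosphine complex adds oxidatively to the formyl C–H bond of 20, the acyl rhodium hydride binds the pendant enol-ether alkene, hydride migrates to the oxygen-bearing carbon C3, and the acyl and C2-alkyl groups of the seven-membered rhodacycle couple by reductive elimination; the closest known reaction is the endo- and enantioselective rhodium-catalysed hydroacylation of ortho-allylbenzaldehydes with 2-alkyl- or 2-aryl-substituted allyl groups, which has not been run on a 2-alkoxyallyl group. The cyclohexanone ring closes in a formal 6-endo-trig mode, both alkene carbons ending inside the ring. The C3 stereocentre is set at the hydride-transfer step, where the axially chiral, twofold-symmetric ligand tells the two alkene faces apart. The step needs rhodium at the terminal carbon (endo over exo), one alkene face, and reductive elimination faster than decarbonylation, loss of benzyl oxide from the position β to rhodium, or alkene migration. The geminal substitution of the alkene makes the alternative tertiary α-alkoxyalkyl rhodium crowded, the twofold ortho substitution of the aldehyde holds formyl group and alkene close, and the neighbouring C8 benzyloxy oxygen can fill a vacant site on the acyl rhodium and so retard loss of CO.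

Step 14
Reactants: 21 (3S)-3,8-bis(benzyloxy)-5-[4-(benzyloxy)-2-oxo-2H-pyran-6-yl]-6-phenyl-3,4-dihydronaphthalen-1(2H)-one
Product: 22 wailupemycin F, (3S)-3,8-dihydroxy-5-(4-hydroxy-2-oxo-2H-pyran-6-yl)-6-phenyl-3,4-dihydronaphthalen-1(2H)-one
Conditions: H2 (1 atm), Pd/C, EtOAc, rt; stopped after uptake of 3 equiv
Reagents that add atoms: none
Why: Catalytic hydrogenolysis of the phenol benzyl ether, the pyrone benzyl ether and the secondary alkyl benzyl ether under neutral conditions, which should leave the β-hydroxy ketone undehydrated and C3 untouched.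

Compound list
1 | 4-bromo-2-chloro-6-fluorobenzaldehyde | O=Cc1c(F)cc(Br)cc1Cl | starting material
2 | benzyl alcohol | OCc1ccccc1 | starting material
3 | sodium benzyl oxide | [Na+].[O-]Cc1ccccc1 | intermediate
4 | 2-(benzyloxy)-4-bromo-6-chlorobenzaldehyde | O=Cc1c(Cl)cc(Br)cc1OCc1ccccc1 | intermediate
5 | phenylboronic acid | OB(O)c1ccccc1 | starting material
6 | 2-(benzyloxy)-6-chloro-4-phenylbenzaldehyde | O=Cc1c(Cl)cc(-c2ccccc2)cc1OCc1ccccc1 | intermediate
7 | 6-(benzyloxy)-2-chloro-3-iodo-4-phenylbenzaldehyde | O=Cc1c(Cl)c(I)c(-c2ccccc2)cc1OCc1ccccc1 | intermediate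
8 | tert-butyl acetate | CC(=O)OC(C)(C)C | starting material
9 | 3-(trimethylsilyl)prop-2-ynal | C[Si](C)(C)C#CC=O | starting material
10 | lithium enolate of tert-butyl acetate | [Li]OC(=C)OC(C)(C)C | intermediate
11 | tert-butyl 3-hydroxy-5-(trimethylsilyl)pent-4-ynoate (racemic) | C[Si](C)(C)C#CC(O)CC(=O)OC(C)(C)C | intermediate
12 | tert-butyl 3-hydroxypent-4-ynoate (racemic) | C#CC(O)CC(=O)OC(C)(C)C | intermediate
13 | tert-butyl 5-[4-(benzyloxy)-2-chloro-3-formyl-6-phenylphenyl]-3-hydroxypent-4-ynoate (racemic) | O=Cc1c(Cl)c(C#CC(O)CC(=O)OC(C)(C)C)c(-c2ccccc2)cc1OCc1ccccc1 | intermediate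
14 | tert-butyl 5-[4-(benzyloxy)-2-chloro-3-formyl-6-phenylphenyl]-3-oxopent-4-ynoate | O=Cc1c(Cl)c(C#CC(=O)CC(=O)OC(C)(C)C)c(-c2ccccc2)cc1OCc1ccccc1 | intermediate
15 | 6-(benzyloxy)-2-chloro-3-(4-hydroxy-2-oxo-2H-pyran-6-yl)-4-phenylbenzaldehyde | O=Cc1c(Cl)c(-c2cc(O)cc(=O)o2)c(-c2ccccc2)cc1OCc1ccccc1 | intermediate
16 | 6-(benzyloxy)-3-[4-(benzyloxy)-2-oxo-2H-pyran-6-yl]-2-chloro-4-phenylbenzaldehyde | O=Cc1c(Cl)c(-c2cc(OCc3ccccc3)cc(=O)o2)c(-c2ccccc2)cc1OCc1ccccc1 | intermediate
17 | 6-(benzyloxy)-3-[4-(benzyloxy)-2-oxo-2H-pyran-6-yl]-4-phenyl-2-(4,4,5,5-tetramethyl-1,3,2-dioxaborolan-2-yl)benzaldehyde | O=Cc1c(B2OC(C)(C)C(C)(C)O2)c(-c2cc(OCc3ccccc3)cc(=O)o2)c(-c2ccccc2)cc1OCc1ccccc1 | intermediate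
18 | 2,3-dibromopropene | C=C(Br)CBr | starting material
19 | 6-(benzyloxy)-3-[4-(benzyloxy)-2-oxo-2H-pyran-6-yl]-2-(2-bromoprop-2-en-1-yl)-4-phenylbenzaldehyde | O=Cc1c(CC(Br)=C)c(-c2cc(OCc3ccccc3)cc(=O)o2)c(-c2ccccc2)cc1OCc1ccccc1 | intermediate
20 | 6-(benzyloxy)-2-[2-(benzyloxy)prop-2-en-1-yl]-3-[4-(benzyloxy)-2-oxo-2H-pyran-6-yl]-4-phenylbenzaldehyde (achiral) | O=Cc1c(OCc2ccccc2)cc(-c2ccccc2)c(-c2cc(OCc3ccccc3)cc(=O)o2)c1CC(=C)OCc1ccccc1 | intermediate
21 | (3S)-3,8-bis(benzyloxy)-5-[4-(benzyloxy)-2-oxo-2H-pyran-6-yl]-6-phenyl-3,4-dihydronaphthalen-1(2H)-one | O=C1C[C@@H](OCc2ccccc2)Cc2c1c(OCc1ccccc1)cc(-c1ccccc1)c2-c1cc(OCc2ccccc2)cc(=O)o1 | intermediate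
22 | wailupemycin F, (3S)-3,8-dihydroxy-5-(4-hydroxy-2-oxo-2H-pyran-6-yl)-6-phenyl-3,4-dihydronaphthalen-1(2H)-one | O=C1C[C@@H](O)Cc2c1c(O)cc(-c1ccccc1)c2-c1cc(O)cc(=O)o1 | target

Total step count: 14. Longest linear sequence: 12 steps (steps 1–3 and 6–14, from 1 to 22); steps 4 and 5 build the alkyne 12 in a side branch.

Steps most likely to fail

Step 13. The rhodium alkyl at C2 may lose benzyl oxide from the β-position and end as a ring-opened benzyl ester. The acyl rhodium hydride may extrude CO, or deliver hydride to the terminal carbon, which leads to the five-membered ketone or to alkene migration. Facial discrimination on an enol ether may also be weak. The fallback closes the same ring through the C2–C3 bond by an aldol reaction and uses only known chemistry. It sets out from 16. Stille coupling with allyltributylstannane (Pd2(dba)3, P(t-Bu)3, CsF, dioxane, 100 °C) should give 2-allyl-6-(benzyloxy)-3-[4-(benzyloxy)-2-oxo-2H-pyran-6-yl]-4-phenylbenzaldehyde F1. MeTi(OiPr)3, which adds to aldehydes but spares lactones, should give the carbinol 1-{2-allyl-6-(benzyloxy)-3-[4-(benzyloxy)-2-oxo-2H-pyran-6-yl]-4-phenylphenyl}ethanol F2. Dess–Martin oxidation should give the methyl ketone 1-{2-allyl-6-(benzyloxy)-3-[4-(benzyloxy)-2-oxo-2H-pyran-6-yl]-4-phenylphenyl}ethanone F3. Cleavage of the terminal alkene (OsO4 cat., NaIO4, 2,6-lutidine, dioxane/H2O) should give the keto aldehyde 2-{2-acetyl-3-(benzyloxy)-6-[4-(benzyloxy)-2-oxo-2H-pyran-6-yl]-5-phenylphenyl}acetaldehyde F4. Enolisation of the methyl ketone with the fitting antipode of Ipc2BCl and Et3N at −78 °C, followed by intramolecular aldol addition to the tethered aldehyde, should give mainly (3S)-8-(benzyloxy)-5-[4-(benzyloxy)-2-oxo-2H-pyran-6-yl]-3-hydroxy-6-phenyl-3,4-dihydronaphthalen-1(2H)-one F5. Hydrogenolysis under the conditions of step 14 brings the fallback back to the route at 22.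

Step 12. The 2-bromoallyl group may lose HBr or isomerise under the hot basic conditions. Benzyl oxide may attack the aldehyde (hydride transfer) or open the pyrone, and the enol ether may hydrolyse during isolation. The fallback replaces the substitution by an oxidative coupling at room temperature. It sets out from 19. Miyaura borylation of the alkenyl bromide (B2pin2, Pd(PPh3)2Cl2, PPh3, KOPh, toluene, 50 °C) should give 6-(benzyloxy)-3-[4-(benzyloxy)-2-oxo-2H-pyran-6-yl]-4-phenyl-2-[2-(4,4,5,5-tetramethyl-1,3,2-dioxaborolan-2-yl)prop-2-en-1-yl]benzaldehyde F6. Chan–Lam-type etherification of this alkenyl boronate with benzyl alcohol 2 (Cu(OAc)2, Et3N, rt, air) comes back to the route at 20.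

Step 10. Oxidative addition at the doubly flanked C–Cl bond may be slow, so that reduction of the chloride and protodeboronation of the crowded ortho-formyl boronate take over. The fallback forms the C4a–C4 bond with the enol ether already in place, by a neutral Stille coupling. 2,3-Dibromopropene 18 and Bu3SnLi (THF, −78 °C) should give tributyl(2-bromoprop-2-en-1-yl)stannane F7. The copper-catalysed etherification of step 12, run on this small molecule with 2, should give tributyl[2-(benzyloxy)prop-2-en-1-yl]stannane F8. The fallback sets out from 16, whose coupling with the stannane (Pd2(dba)3, P(t-Bu)3, CsF, dioxane, 100 °C) comes back to the route at 20 and bypasses 17 and 19.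

Further compounds
F1 | step 13 | 2-allyl-6-(benzyloxy)-3-[4-(benzyloxy)-2-oxo-2H-pyran-6-yl]-4-phenylbenzaldehyde | O=Cc1c(CC=C)c(-c2cc(OCc3ccccc3)cc(=O)o2)c(-c2ccccc2)cc1OCc1ccccc1
F2 | step 13 | 1-{2-allyl-6-(benzyloxy)-3-[4-(benzyloxy)-2-oxo-2H-pyran-6-yl]-4-phenylphenyl}ethanol (racemic) | CC(O)c1c(CC=C)c(-c2cc(OCc3ccccc3)cc(=O)o2)c(-c2ccccc2)cc1OCc1ccccc1
F3 | step 13 | 1-{2-allyl-6-(benzyloxy)-3-[4-(benzyloxy)-2-oxo-2H-pyran-6-yl]-4-phenylphenyl}ethanone | CC(=O)c1c(CC=C)c(-c2cc(OCc3ccccc3)cc(=O)o2)c(-c2ccccc2)cc1OCc1ccccc1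
F4 | step 13 | 2-{2-acetyl-3-(benzyloxy)-6-[4-(benzyloxy)-2-oxo-2H-pyran-6-yl]-5-phenylphenyl}acetaldehyde | CC(=O)c1c(CC=O)c(-c2cc(OCc3ccccc3)cc(=O)o2)c(-c2ccccc2)cc1OCc1ccccc1
F5 | step 13 | (3S)-8-(benzyloxy)-5-[4-(benzyloxy)-2-oxo-2H-pyran-6-yl]-3-hydroxy-6-phenyl-3,4-dihydronaphthalen-1(2H)-one | O=C1C[C@@H](O)Cc2c1c(OCc1ccccc1)cc(-c1ccccc1)c2-c1cc(OCc2ccccc2)cc(=O)o1
F6 | step 12 | 6-(benzyloxy)-3-[4-(benzyloxy)-2-oxo-2H-pyran-6-yl]-4-phenyl-2-[2-(4,4,5,5-tetramethyl-1,3,2-dioxaborolan-2-yl)prop-2-en-1-yl]benzaldehyde | O=Cc1c(CC(=C)B2OC(C)(C)C(C)(C)O2)c(-c2cc(OCc3ccccc3)cc(=O)o2)c(-c2ccccc2)cc1OCc1ccccc1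
F7 | step 10 | tributyl(2-bromoprop-2-en-1-yl)stannane | CCCC[Sn](CCCC)(CCCC)CC(Br)=C
F8 | step 10 | tributyl[2-(benzyloxy)prop-2-en-1-yl]stannane | CCCC[Sn](CCCC)(CCCC)CC(=C)OCc1ccccc1
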